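The oxirane is made last by catalyst-controlled epoxidation of the (Z)-C13=C14 alkene of an oxocene; the oxocene is closed by ring-closing metathesis between an O-allyl ether on C8 and a methylidene on C13.
Ring B and the C8–O bond come from a proton-initiated cation–olefin cyclisation: the C1=C10 alkene of a monocyclic ring A gives the C10 cation, the (E)-C8=C9 alkene adds, and the C13 ketone oxygen terminates.
Ring A comes from an enantioselective Diels–Alder reaction of the acyclic (E)-diene C2=C1–C10(Me)=C5 (three steps from geranylacetone) with (Z)-3-bromo-2-methylacrolein (C3=C4); it makes C2–C3 and C4–C5 and brings in the C3 bromine, and the formyl group then becomes the second C4 methyl.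
Enabling feature: ring A (C1–C5, C10) carries Br on C3 next to the quaternary C4 and the methyl-bearing quaternary C10; written with a C1=C10 double bond it is a cyclohexene, a [4+2] retron, and that same alkene is later the latent C10 cation that closes ring B.
Ring order: ring A (step 6), ring B (step 9), oxocane (step 12), oxirane (step 13).

Key step: step 6

Remark: atom numbers are labdane numbers (C1–C20), used only as locants; configurations are those of the CIP descriptors and the SMILES.
Assumption: the oxazaborolidinium catalyst shields the enal face predicted by the formyl C–H···O model for 2-substituted acroleins; should the sense be opposite, the (S)-catalyst is taken and nothing else changes.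

Step 1
Reactants: 1 (E)-geranylacetone
Product: 2 2-[(3E)-4,8-dimethylnona-3,7-dien-1-yl]-2-methyl-1,3-dioxolane
Conditions: ethylene glycol, PPTS (cat.), benzene, reflux (Dean–Stark)
Reagents that add atoms: ethylene glycol OCCO
Why: Acid-catalysed ketalisation with azeotropic removal of water masks the methyl ketone (the later cyclisation terminator) against the ylide, Lewis-acid and hydrazide steps; no stereocentre is formed.

Step 2
Reactants: 2
Product: 4 (2E,6E)-2,6-dimethyl-9-(2-methyl-1,3-dioxolan-2-yl)nona-2,6-dienal, via allylic alcohol 3 (not isolated)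
Conditions: SeO2 (cat.), t-BuOOH (in decane), salicylic acid (cat.), CH2Cl2, 0 °C → rt; crude alcohol/aldehyde mixture then MnO2, CH2Cl2, rt
Reagents that add atoms: selenium dioxide O=[Se]=O (oxygen carrier); tert-butyl hydroperoxide CC(C)(C)OO (terminal oxidant)
Why: Sharpless allylic oxidation (ene reaction then [2,3]-sigmatropic shift) attacks the (E)-methyl group of the terminal isopropylidene unit, so the new C1 oxygen function is fixed trans to the chain, and MnO2 converges the mixture to the (E)-enal.

Step 3
Reactants: 4
Product: 5 2-[(3E,7E)-4,8-dimethyldeca-3,7,9-trien-1-yl]-2-methyl-1,3-dioxolane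
Conditions: Ph3PCH3Br, n-BuLi, THF, 0 °C → rt
Reagents that add atoms: methyltriphenylphosphonium bromide C[P+](c1ccccc1)(c1ccccc1)c1ccccc1.[Br-]
Why: Wittig methylenation (1,2-addition of the unstabilised ylide to the enal) adds C2 and completes the (E)-1,3-diene without touching the ketal or the existing alkene geometry.

Step 4
Reactants: 6 prop-2-yn-1-ol
Product: 8 (2Z)-3-bromo-2-methylprop-2-en-1-ol, via cyclic alkenylmagnesium alkoxide 7 (not isolated)
Conditions: MeMgBr (2.5 equiv), CuI (copper monoiodide, 10 mol%), THF, −10 °C → rt; then NBS, THF, −78 → 0 °C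
Reagents that add atoms: methylmagnesium bromide C[Mg]Br; N-bromosuccinimide O=C1CCC(=O)N1Br
Why: Copper-catalysed anti-carbomagnesiation of the propargylic magnesium alkoxide puts methyl on C2 and magnesium on C3 within a five-membered chelate, so bromination of the C–Mg bond with retention should give the (Z)-bromoalkene with Br cis to CH2OH.

Step 5
Reactants: 8
Product: 9 (2Z)-3-bromo-2-methylprop-2-enal
Conditions: activated MnO2, CH2Cl2, 0 °C → rt, dark; used at once
Reagents that add atoms: none
Why: Neutral allylic oxidation with MnO2 should give the enal without E/Z isomerisation of the bromoalkene.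

Step 6
Reactants: 5 (diene), 9 (dienophile)
Product: 10 (1R,2S,6R)-6-bromo-1,3-dimethyl-2-[(3E)-3-methyl-6-(2-methyl-1,3-dioxolan-2-yl)hex-3-en-1-yl]cyclohex-3-ene-1-carbaldehyde
Conditions: (R)-oxazaborolidinium triflimide [from (R)-α,α-diphenylprolinol, o-tolylboroxine and Tf2NH; 20 mol%], CH2Cl2, −78 → −40 °C
Reagents that add atoms: none
Why: Lewis-acid-catalysed Diels–Alder reaction in which the boron-bound s-trans enal 9 reacts through a concerted but asynchronous [4+2] transition state, the bond from the enal β-carbon C3 (bearing Br) to the unsubstituted diene terminus C2 leading and the bond from the α-carbon C4 to C5 following. The closest known reaction type is the oxazaborolidinium-catalysed enantioselective Diels–Alder reaction of 2-substituted acroleins (2-methyl- and 2-bromoacrolein) with acyclic and 1-vinylcycloalkene-type dienes. Ring A is closed by an intermolecular suprafacial–suprafacial [4+2] cycloaddition that makes C2–C3 and C4–C5 and leaves the C1=C10 alkene. C3 is set by the (Z)-geometry of 9 together with the enal face left open by the catalyst; C5 is set by the (E)-geometry of the diene in the formyl-endo arrangement (CHO and Br both endo, hence cis to the C5 side chain); the transient centre C4 (Me, CHO) follows from the same suprafacial addition and disappears when CHO becomes CH3. The step needs "ortho" regiochemistry, endo selectivity and site selectivity: the alkyl group on the C5 terminus makes C2 the more nucleophilic end of the 1,2-disubstituted diene (as in 1-vinylcyclohexene, which adds "ortho" to 2-substituted acroleins), Lewis-acid activation favours the formyl-endo mode, and the isolated C8=C9 alkene and the ketal are neither diene nor dienophile under these conditions.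

Step 7
Reactants: 10
Product: 12 2-{(3E)-6-[(1S,5R)-5-bromo-2,6,6-trimethylcyclohex-2-en-1-yl]-4-methylhex-3-en-1-yl}-2-methyl-1,3-dioxolane, via tosylhydrazone 11 (not isolated)
Conditions: TsNHNH2, THF, rt; then catecholborane, CHCl3, 0 °C; then NaOAc·3H2O, reflux
Reagents that add atoms: none
Why: Caglioti–Kabalka deoxygenation (hydride addition to the tosylhydrazone, loss of sulfinate and N2 through a diazene) turns CHO into CH3 and so makes C4 the gem-dimethyl carbon under non-basic conditions that should spare the secondary bromide, the alkenes and the ketal.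

Step 8
Reactants: 12
Product: 13 (5E)-8-[(1S,5R)-5-bromo-2,6,6-trimethylcyclohex-2-en-1-yl]-6-methyloct-5-en-2-one
Conditions: 1 M HCl, THF, rt
Reagents that add atoms: water O
Why: Acid hydrolysis of the dioxolane frees the C13 ketone needed as internal nucleophile, while the neopentyl secondary bromide and the trisubstituted alkenes are inert to dilute aqueous acid at room temperature.

Step 9
Reactants: 13
Product: 15 (3R,5S,8S,9S,10R)-3-bromo-8-hydroxy-14,15-dinorlabdan-13-one, via tricyclic enol ether 14 (not isolated)
Conditions: FSO3H (promoter, excess), 2-nitropropane, −78 °C; Et3N quench; then 1 M HCl, THF/H2O, rt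
Reagents that add atoms: water O
Why: Proton-initiated cation–olefin cyclisation of an α-monocyclofarnesyl-type ketone: Markovnikov protonation of C1=C10 gives the tertiary C10 cation, the (E)-C8=C9 alkene adds through a chair transition state (trans ring fusion, C10 methyl axial) and the ketone oxygen captures C8 anti to the new C9–C10 bond (8-O equatorial, 8-methyl and 9-H axial), so the existing C5 centre controls C10, C9 and C8; dilute acid then hydrolyses the cyclic enol ether to the ketol.

Step 10
Reactants: 15
Product: 16 (3R,5S,8S,9S,10R)-3-bromo-14,15-dinorlabd-13(16)-en-8-ol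
Conditions: Ph3PCH3Br (3 equiv), KOtBu (3 equiv), THF, 0 → 50 °C
Reagents that add atoms: methyltriphenylphosphonium bromide C[P+](c1ccccc1)(c1ccccc1)c1ccccc1.[Br-]
Why: Wittig methylenation with excess ylide (one equivalent of base is taken up by the tertiary OH) converts the methyl ketone, in equilibrium with its hemiketal, into the 1,1-disubstituted alkene needed for ring closure; no stereocentre is affected.

Step 11
Reactants: 16
Product: 17 (3R,5S,8S,9S,10R)-8-allyloxy-3-bromo-14,15-dinorlabd-13(16)-ene
Conditions: KH, THF, 0 °C; allyl bromide, Bu4NI (cat.), 0 °C → rt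
Reagents that add atoms: allyl bromide C=CCBr
Why: Williamson etherification of the potassium tertiary alkoxide with the reactive allylic bromide; the equatorial neopentyl C3 bromide has no anti-periplanar hydrogen and is closed to SN2 attack, so it should survive.

Step 12
Reactants: 17
Product: 18 (3R,5S,8S,9S,10R,13Z)-3-bromo-8,15-epoxylabd-13-ene
Conditions: second-generation Grubbs catalyst (H2IMes)(PCy3)Cl2Ru=CHPh (10 mol%), toluene (2 mM), 80 °C
Reagents that add atoms: none
Why: Ring-closing metathesis forms the eight-membered cyclic ether with a trisubstituted alkene that must be Z in the ring; the trans-diequatorial C8–O and C9–C11 bonds on the rigid decalin and the fully substituted C8 hold the two alkenes close, and high dilution suppresses oligomers.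

Step 13
Reactants: 18
Product: 19 (3R,5S,8S,9S,10R,13S,14R)-3-bromo-8,15:13,14-diepoxylabdane (CNP0311742.1)
Conditions: D-fructose-derived Shi ketone (30 mol%), Oxone (2KHSO5·KHSO4·K2SO4), K2CO3, Bu4NHSO4, MeCN/CH2(OMe)2/aq. Na2B4O7 buffer, 0 °C
Reagents that add atoms: potassium peroxymonosulfate [K+].[O-]S(=O)(=O)OO
Why: Shi asymmetric epoxidation (chiral dioxirane, spiro transition state): for a trisubstituted ring alkene of the 1-substituted cycloalkene type this ketone should deliver oxygen to the face that gives (13S,14R), catalyst control being chosen because the ring itself does not clearly distinguish the two faces, and the syn addition keeps C12 and C15 cis on the oxirane.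

Compound list
1 | (5E)-6,10-dimethylundeca-5,9-dien-2-one [(E)-geranylacetone] | CC(=O)CC/C=C(\C)CCC=C(C)C | starting material
2 | 2-[(3E)-4,8-dimethylnona-3,7-dien-1-yl]-2-methyl-1,3-dioxolane | CC1(CC/C=C(\C)CCC=C(C)C)OCCO1 | intermediate
3 | (2E,6E)-2,6-dimethyl-9-(2-methyl-1,3-dioxolan-2-yl)nona-2,6-dien-1-ol | OC/C(C)=C/CC/C(C)=C/CCC1(C)OCCO1 | intermediate
4 | (2E,6E)-2,6-dimethyl-9-(2-methyl-1,3-dioxolan-2-yl)nona-2,6-dienal | O=C/C(C)=C/CC/C(C)=C/CCC1(C)OCCO1 | intermediate
5 | 2-[(3E,7E)-4,8-dimethyldeca-3,7,9-trien-1-yl]-2-methyl-1,3-dioxolane | C=C/C(C)=C/CC/C(C)=C/CCC1(C)OCCO1 | intermediate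
6 | prop-2-yn-1-ol | C#CCO | starting material
7 | 4-methyl-2,5-dihydro-1,2-oxamagnesole (cyclic (Z)-alkenylmagnesium alkoxide) | CC1=C[Mg]OC1 | intermediate
8 | (2Z)-3-bromo-2-methylprop-2-en-1-ol | OC/C(C)=C\Br | intermediate
9 | (2Z)-3-bromo-2-methylprop-2-enal | O=C/C(C)=C\Br | intermediate
10 | (1R,2S,6R)-6-bromo-1,3-dimethyl-2-[(3E)-3-methyl-6-(2-methyl-1,3-dioxolan-2-yl)hex-3-en-1-yl]cyclohex-3-ene-1-carbaldehyde | CC1=CC[C@@H](Br)[C@@](C)(C=O)[C@H]1CC/C(C)=C/CCC1(C)OCCO1 | intermediate
11 | N-tosylhydrazone of 10 | CC1=CC[C@@H](Br)[C@@](C)(/C=N/NS(=O)(=O)c2ccc(C)cc2)[C@H]1CC/C(C)=C/CCC1(C)OCCO1 | intermediate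
12 | 2-{(3E)-6-[(1S,5R)-5-bromo-2,6,6-trimethylcyclohex-2-en-1-yl]-4-methylhex-3-en-1-yl}-2-methyl-1,3-dioxolane | CC1=CC[C@@H](Br)C(C)(C)[C@H]1CC/C(C)=C/CCC1(C)OCCO1 | intermediate
13 | (5E)-8-[(1S,5R)-5-bromo-2,6,6-trimethylcyclohex-2-en-1-yl]-6-methyloct-5-en-2-one | CC1=CC[C@@H](Br)C(C)(C)[C@H]1CC/C(C)=C/CCC(C)=O | intermediate
14 | (3R,5S,8S,9S,10R)-3-bromo-8,13-epoxy-14,15-dinorlabd-12-ene (tricyclic enol ether) | CC1(C)[C@H](Br)CC[C@]2(C)[C@@H]1CC[C@]1(C)OC(C)=CC[C@@H]21 | intermediate
15 | (3R,5S,8S,9S,10R)-3-bromo-8-hydroxy-14,15-dinorlabdan-13-one | CC1(C)[C@H](Br)CC[C@]2(C)[C@@H]1CC[C@](C)(O)[C@H]2CCC(C)=O | intermediate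
16 | (3R,5S,8S,9S,10R)-3-bromo-14,15-dinorlabd-13(16)-en-8-ol | CC1(C)[C@H](Br)CC[C@]2(C)[C@@H]1CC[C@](C)(O)[C@H]2CCC(C)=C | intermediate
17 | (3R,5S,8S,9S,10R)-8-allyloxy-3-bromo-14,15-dinorlabd-13(16)-ene | CC1(C)[C@H](Br)CC[C@]2(C)[C@@H]1CC[C@](C)(OCC=C)[C@H]2CCC(C)=C | intermediate
18 | (3R,5S,8S,9S,10R,13Z)-3-bromo-8,15-epoxylabd-13-ene | CC1(C)[C@H](Br)CC[C@]2(C)[C@@H]1CC[C@]1(C)OC/C=C(C)\CC[C@@H]21 | intermediate
19 | (3R,5S,8S,9S,10R,13S,14R)-3-bromo-8,15:13,14-diepoxylabdane (CNP0311742.1) | CC1(C)[C@H](Br)CC[C@]2(C)[C@@H]1CC[C@]1(C)OC[C@H]3O[C@@]3(C)CC[C@@H]21 | target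

Total step count: 13. Longest linear sequence: 11 steps (steps 1–3 and 6–13).

Steps most likely to fail

Step 6 (Diels–Alder). What may go wrong: erosion of regio- or endo-selectivity (the C5-alkyl and C10-methyl groups of the diene direct in opposite senses, and a formyl-exo approach would invert C5), E/Z isomerisation of the bromo-enal on the Lewis acid, or poor π-facial discrimination. Should only the formyl-exo mode be the problem, the (E)-isomer of 9 with the (S)-catalyst would give the required C3 and C5 configurations. The fallback replaces the cycloaddition by a bromonium-initiated polyene cyclisation; it sets out from diene 5 and comes back to the route at enol ether 14. Hydroboration of the terminal vinyl group of 5 with 9-BBN in THF should give B-alkyl-9-borabicyclononane F1. B-alkyl Suzuki–Miyaura coupling of this borane with 1-bromo-2-methylprop-1-ene (Pd(dppf)Cl2, K3PO4, THF/DMF/H2O) should give (5E,9E)-farnesylacetone ethylene ketal F2, and 1 M HCl in THF should free (5E,9E)-farnesylacetone F3. An enantioselective bromonium-induced bicyclisation (1,3-dibromo-5,5-dimethylhydantoin with a chiral BINOL-derived thiophosphoramide Lewis-base catalyst, low temperature) should then form the C3–Br bond, rings A and B and the C8–O bond in one chair–chair cascade terminated by the ketone oxygen. This gives 14 with equatorial bromine and trans ring fusion, which is hydrolysed as in step 9.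

Step 9 (cation–olefin cyclisation). What may go wrong: loss of the C5 configuration when the C10 cation loses H5 to the tetrasubstituted C5=C10 alkene and is reprotonated, initiation at C8=C9 (leading to a monocyclic dihydropyran), or proton loss from C8 instead of capture by oxygen. The fallback uses radical instead of cationic initiation; it sets out from ketone 13 and comes back at enol ether 14. A hydrogen-atom-transfer-initiated radical–polar crossover bicyclisation (Co(salen) complex of divalent cobalt, N-fluoro-2,4,6-trimethylpyridinium triflate, PhSiH3, CH2Cl2, 0 °C) should place H on C1 and let the tertiary C10 radical add in 6-endo fashion to C8=C9 through the same chair. The tertiary C8 radical is then oxidised to the cation and trapped by the ketone oxygen. A C10 radical cannot lose H5 as a proton, so C5 is not scrambled. It makes no new compound F0.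

Step 13 (epoxidation). What may go wrong: low facial selectivity or slow oxygen transfer if the preferred conformation of the oxocene presents the face that the catalyst does not address (mismatched double diastereoselection). The fallback uses anti addition followed by ring closure instead of direct oxygen transfer; it sets out from oxocene 18 and comes back at target 19. NBS in aqueous DME at 0 °C should form the bromonium ion on the exposed face and open it with water at the more substituted C13 from the opposite face, giving (3R,5S,8S,9S,10R,13S,14S)-3,14-dibromo-8,15-epoxylabdan-13-ol F4. K2CO3 in MeOH should then close the oxirane by SN2 displacement of bromide at C14, which puts the oxygen on the face opposite to the one attacked by electrophilic oxidants.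

Further compounds
F1 | step 6 | 9-[(3E,7E)-3,7-dimethyl-10-(2-methyl-1,3-dioxolan-2-yl)deca-3,7-dien-1-yl]-9-borabicyclo[3.3.1]nonane | CC1(CC/C=C(\C)CC/C=C(\C)CCB2C3CCCC2CCC3)OCCO1
F2 | step 6 | 2-methyl-2-[(3E,7E)-4,8,12-trimethyltrideca-3,7,11-trien-1-yl]-1,3-dioxolane | CC(C)=CCC/C(C)=C/CC/C(C)=C/CCC1(C)OCCO1
F3 | step 6 | (5E,9E)-6,10,14-trimethylpentadeca-5,9,13-trien-2-one | CC(C)=CCC/C(C)=C/CC/C(C)=C/CCC(C)=O
F0 | step 9 | none | none
F4 | step 13 | (3R,5S,8S,9S,10R,13S,14S)-3,14-dibromo-8,15-epoxylabdan-13-ol | CC1(C)[C@H](Br)CC[C@]2(C)[C@@H]1CC[C@]1(C)OC[C@H](Br)[C@@](C)(O)CC[C@@H]21
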